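The mono adduct stands at a fork: with the coupling partner it can become double product, and with the capture agent it can become trapped intermediate.

| setting | elm | oak | zeta | epsilon | alpha |
|---|---|---|---|---|---|
| starting material | 10 mM | 10 mM | 10 mM | 10 mM | 10 mM |
| coupling partner | 22 mM | 37 mM | 15.0 mM | 20.0 mM | 25.0 mM |
| capture agent | 3 mM | 3 mM | 3.00 mM | 3.00 mM | 3.00 mM |
| remark | run made earlier | run made earlier |  |  |  |
| time |  |  | 1.0 h | 1.0 h | 1.0 h |

| run | time / min | double product / % |
|---|---|---|
| elm | 5.00 | 71.3 |
| elm | 10.0 | 86.2 |
| elm | 15.0 | 90.0 |
| elm | 30.0 | 90.5 |
| elm | 60.0 | 92.3 |
| oak | 12.0 | 98.6 |
| oak | 25.0 | 97.6 |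
| oak | 40.0 | 96.5 |
| oak | 50.0 | 97.1 |
| oak | 60.0 | 96.5 |

(standard deviation of a reading: 1 percentage point)

- steps under discussion: starting material + coupling partner -> mono adduct; mono adduct + capture agent -> trapped intermediate; double product -> over-reaction product; coupling partner + mono adduct -> double product

- how much double product is there at the end, in percent of the starting material charged: for each flask in turn (zeta, epsilon, alpha)

I fold the charges into one capture number: capture agent charged, over the coupling partner remaining once each starting material has taken one partner. This number takes the first addition as finished before the fork and weighs charges with no rate constants in it, so it rests on an assumption about speed, and what the speeds do is left to a factor read from the runs. It is 0.250 in elm and 0.111 in oak. Their last two readings, averaged, fall short of the whole charge by 8.60% and 3.20%. Dividing gives the readings 0.344 and 0.288, so I take their mean, the shortfall factor, the fraction of the charge missing from double product per unit of capture number: 0.316.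

Epsilon has capture number 0.300, so I expect 90.5%. Alpha has 0.200, so I expect 93.7%. Zeta has 0.600, which gives 81.0%. But double product takes two partners, so zeta's partner, its limiting reagent, pays for at most 75.0% of the charge, less than that reckoning. One number is not enough there, and for zeta I commit only to staying under this cover.

The forecast says 50.5%, 87.5% and 93.5%, holding that “partner and capture agent compete for the mono adduct”.

The flasks give 58.3%, 89.1% and 93.5%.

    starting material + coupling partner → mono adduct (k = 0.992 M⁻¹ s⁻¹)
    mono adduct + capture agent → trapped intermediate (k = 0.129 M⁻¹ s⁻¹)
    double product → over-reaction product (k = 8.42 × 10⁻⁶ s⁻¹)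
    coupling partner + mono adduct → double product (k = 0.864 M⁻¹ s⁻¹)

Zeta lies 7.8 percentage points above the forecast and under the cover, and at the end it still holds 9.95% as starting material and 12.4% as mono adduct, with coupling partner at 0% of its charge. The shortfall factor times epsilon's capture number gives 9.48%, and epsilon falls short by 10.9%. For alpha the same product gives 6.32%, and alpha falls short by 6.50%.

(The runs stem from a simulated flask with constants of no real substance; scatter was added.)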